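- X, as the fraction x of the G charged, is what you must predict: delta stays at 25 °C, while eta goes to 45 °C after 30 s, and both are read at 2.5 min.

in all of them: G 39 mM
- south-east: Q 0.60 equiv; E 0.78 mM; temperature 20 °C; run made earlier
- east: Q 1.4 equiv; E 0.78 mM; temperature 35 °C; run made earlier
- south: Q 0.90 equiv; E 1.6 mM; temperature 20 °C; run made earlier
- delta: Q 0.900 equiv; E 0.780 mM; at 25 °C throughout; time 2.5 min
- eta: Q 0.900 equiv; E 0.780 mM; at 25 °C until 30 s, from then on at 45 °C; time 2.5 min

| run | time / s | X / % |
|---|---|---|
| south-east | 10.0 | 13.1 |
| south-east | 15.0 | 18.3 |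
| south-east | 25.0 | 25.0 |
| south-east | 50.0 | 37.5 |
| south-east | 90.0 | 47.1 |
| east | 10.0 | 53.0 |
| east | 15.0 | 65.5 |
| east | 30.0 | 79.4 |
| east | 60.0 | 86.6 |
| south | 20.0 | 30.6 |
| south | 40.0 | 46.4 |
| south | 50.0 | 51.0 |
| south | 80.0 | 60.2 |
| south | 90.0 | 63.6 |

(scatter of a reading: 0.5 percentage points)

- the numbers in the tables scatter by 0.5 percentage points (one standard deviation)
- a reading or a percentage of X counts all its forms, free or not

- the flask that ends with the higher amount of X, in percent of the G charged, or "neither" when 2 percentage points or less lies between them (delta / eta / neither)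
- final X, as a percentage of the G charged, in delta
- final X, as a percentage of the G charged, in eta

- Start with a clock. If G and Q react one to one, dx/dt = κ(free G fraction)(q − x), where q is the usable Q per G charged, and integrating this forward law turns a single reading into κ.
- Suppose E takes Q one for one; then q is 0.580 in the south-east run and 1.38 in the east run. Their first readings give 0.0275 /s at 20 °C and 0.0712 /s at 35 °C.
- Interpolating ln κ in temperature gives the capture rate, the rate per unit of q at which a G is taken, at 25 °C: 0.0378 /s.
- But E may be a bystander. For the south run at 90.0 s, the clock gives 64.2 % with E subtracted and 66.4 % without, against a reading of 63.6 %, so the subtraction stays.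
- Delta and eta therefore have q = 0.880. In delta, the lifetime of G, 1/(κq), is 30.1 s, so 2.5 min holds 4.98 lifetimes and the integrated law gives 78.3 %. Eta should hold 48.3 % at its change.
- Yet this law has no way back. For the east run at 60.0 s it gives 93.7 %, and the reading is 86.6 %, with a scatter of 0.5 percentage points. The east flask is falling short, and that reading gives a stopping quotient, x over free G times free Q, of 12.6.
- In eta after the change, κ extrapolates to 0.134 /s, and the lifetime on the remaining Q is 18.8 s, so the remaining time holds 6.38 lifetimes.
- Eta should thus reach its stop. I assume that heat lowers the quotient, so my estimate for eta lies under the 69.7 % that the east value gives. That is kinetic against thermodynamic control: I put delta somewhat under 78.3 % and ahead of eta.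
- The forecast says delta, with 75 % for delta and 57 % for eta, and holds that “E has little kinetic effect”, where I subtract E from Q.
- The simulation gives delta as the higher flask: delta ends at 74.4 % and eta at 64.8 %.

    G + Q ⇌ X + L (K = 3.80, k = 1.00 /M/s, Ea = 51.0 kJ/mol, ΔH = −58.0 kJ/mol)
    Q + E → J (k = 330 /M/s, Ea = 45.0 kJ/mol)
    D ⇌ X, rate k3*(cs3 - [X]) while solid is left; crystals form when [X] > cs3 (solubility = 4.30 mM, k = 3.18 /s)
    (constants at 25 °C)

- Delta ends 3.9 points under the clock's figure from 0.0378 /s. Now take the neighbour of delta charged with 3.60 equiv of Q, so q is 3.58. Q stands in large excess, so the clock treats G's loss in this neighbour as pseudo-first-order, with a lifetime of 7.39 s, and 2.5 min holds 20.3 lifetimes. In this neighbour flask, nearly all of the G charged ends as X, at 98.9 %, and G stands at 1.11 %.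

(The numbers in the tables were computed for an exercise; the scatter is artificial.)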